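**Early hours.** Early on in this flask, solid reagent went into solution faster than solid substrate, with coefficients of 9.8 × 10⁻⁴ s⁻¹ against 4.8 × 10⁻⁵ s⁻¹, so I reckoned with partner present from the outset.

solid substrate 0.050 M; solid reagent 0.900 equiv; time 10 h

    solid substrate ⇌ dissolved substrate, rate k1*(cs1 - [dissolved substrate]) while solid is left; crystals form when [dissolved substrate] > cs1 (cs1 = 24 mM, k1 = 4.8 × 10⁻⁵ s⁻¹)
    dissolved substrate + partner → target (k2 = 0.044 L mol⁻¹ s⁻¹)
    dissolved substrate + target → side product (k3 = 0.061 L mol⁻¹ s⁻¹)
    solid product ⇌ target, rate k4*(cs4 - [target]) while solid is left; crystals form when [target] > cs4 (cs4 = 18 mM, k4 = 0.0053 s⁻¹)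
    solid substrate → decomposition product (k5 = 1.3 × 10⁻⁸ s⁻¹)
    partner ⇌ dormant form (K6 = 0.37, k6 = 4.9 × 10⁻⁵ s⁻¹)
    solid reagent ⇌ partner, rate k7*(cs7 - [partner]) while solid is left; crystals form when [partner] > cs7 (cs7 = 27 mM, k7 = 9.8 × 10⁻⁴ s⁻¹)

- a species is counted by the solid substrate in it: one side product counts as two
- amounts and yields of target count solid product too
- given per volume of solution although it is solid: solid substrate, solid product, solid reagent
- at the start none of the solid substrate is in solution
- at the start none of the solid reagent is in solution
- dissolved substrate means what is dissolved; the solid is not counted in it
- run time (flask): 10 h

- amount of target and solid product together at 10 h, in percent of the solid substrate charged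
- concentration of dissolved substrate in solution at 10 h, in percent of saturation

**Balance ratio.** Dissolved substrate reacts with partner to make target, or with target to make side product, and it stands as a factor in both rates. Target therefore stops gaining when target over partner equals the rate constant for making target over the one for making side product. I called this the balance ratio, a selectivity factor, and it came to 0.721.

**First way.** I held partner at its solubility, 27 mM. That put the target ceiling at 19.5 mM, or 39.0 % of the charge.

**Second way.** I counted partner instead. The charge was 45.0 mM, and solid substrate could deliver at most 41.5 mM by the end. Making a target uses one partner, while losing a target to side product uses none, so partner used is half of delivered plus target. With target at balance and the dormant form at equilibrium, target came to 10.1 mM, or 20.2 %, with partner at 14.0 mM.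

**The cheat.** The first way needed 67.5 mM of partner in its three forms, more than the 45.0 mM charged. So the first way cheated, and I kept the second. At balance the two reactions consume dissolved substrate equally, which put it at 3.74 % of saturation. Target stayed below its solubility of 18 mM, so I expected no crystals.

**The forecast.** The forecast gave 22.1 % and 3.6 %, with target "peaking near 11.2 mM and never reaching 18 mM, so no solid product forms". Its yield stood 1.9 percentage points above mine.

**The result.** This flask gave 22.4 % and 3.57 %. Left for 100 h, it held 20.0 %. At 10.0 h partner stood at 0.0136 M, and the balance ratio turns that into 19.7 % of the charge. The flask's target stood above this, so at that moment target was being eaten faster than it was made.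

**A neighbour.** The neighbour with 3.60 equiv of solid reagent had 180 mM of it charged, more than the first way needed, so there its ceiling of 39.0 % was honest. That neighbour reached 28.7 %, below the ceiling.

(The numbers of this flask were set for the occasion; the rest is arithmetic.)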